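**Plan**
Retrosynthesis: the three phenols are unmasked last. The Cα=Cβ enone bond is cut (Claisen–Schmidt) to a 6-acetylchroman-3-ol and 4-hydroxybenzaldehyde. The O1–C2 bond of the dihydropyran is then cut to an ortho-(epoxyprenyl)phenol, and the C4–C4a bond is traced through a [3,3] shift to an O-4 tertiary ether of phloroacetophenone.
Enabling feature: in the dihydropyran ring the fully substituted ether carbon C2 (two methyls, bonded to O1) is the direct neighbour of the carbinol carbon C3. O1 sits on C8a, next to C4a that carries the C4 methylene, and para to the acyl-bearing C6. This O1–C2(Me2)–C3(OH)–C4 array is what a prenyl epoxide leaves when the adjacent phenol attacks its more substituted carbon.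
Forward order: both benzene rings are purchased. O-4 is etherified and O-2/O-6 are masked, then the Claisen shift places the prenyl chain on C3 of the acetophenone and frees O-4 as the only phenol. Epoxidation and acid-induced closure build the dihydropyran, the only ring made, and the cinnamoyl arm is attached afterwards.
Stereochemistry: the sole stereocentre, C3 (R), comes from a Shi epoxidation with the D-fructose-derived ketone and is carried through because its C–O bond is never broken. The E-enone results from E1cB dehydration under thermodynamic control.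

Key step: step 8

Remark: 3-chloro-3-methylbut-1-yne is treated as a purchasable reagent; locants O-2, O-4, O-6 refer to the acetophenone (C1 bears the acetyl group) and locants O1–C8a to the chroman.

Step 1
Reactants: 1 2,4,6-trihydroxyacetophenone; 2 3-chloro-3-methylbut-1-yne
Product: 3 1-[2,6-dihydroxy-4-(2-methylbut-3-yn-2-yloxy)phenyl]ethan-1-one
Conditions: 2 (1.1 equiv), DBU (1.2 equiv), CuCl2·2H2O (1 mol%), MeCN, −5 to 0 °C
Reagents that add atoms: none
Why: Copper-catalysed propargylic etherification of a phenol with a tertiary propargyl chloride should occur at O-4, because this is the most acidic hydroxyl and the only one not hydrogen-bonded to the acetyl carbonyl, so one equivalent of base produces mainly the 4-phenoxide.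

Step 2
Reactants: 3 1-[2,6-dihydroxy-4-(2-methylbut-3-yn-2-yloxy)phenyl]ethan-1-one
Product: 4 1-[2,6-bis(methoxymethoxy)-4-(2-methylbut-3-yn-2-yloxy)phenyl]ethan-1-one
Conditions: NaH (2.5 equiv), MOMCl (3 equiv), DMF, 0 °C → rt
Reagents that add atoms: chloromethyl methyl ether (MOMCl), COCCl
Why: In this Williamson-type O-alkylation sodium hydride breaks the chelate of the ortho hydroxyls so that both become acetals, while the ketone, the alkyne and the tertiary ether are inert at this temperature.

Step 3
Reactants: 4 1-[2,6-bis(methoxymethoxy)-4-(2-methylbut-3-yn-2-yloxy)phenyl]ethan-1-one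
Product: 5 1-[2,6-bis(methoxymethoxy)-4-(2-methylbut-3-en-2-yloxy)phenyl]ethan-1-one
Conditions: H2 (1 atm), Lindlar catalyst, quinoline, EtOAc, rt
Reagents that add atoms: none
Why: Lindlar semihydrogenation stops at the monosubstituted alkene because the poisoned palladium binds the alkyne preferentially, and it leaves the aryl ketone, the MOM acetals and the allylic C–O bond untouched.

Step 4
Reactants: 5 1-[2,6-bis(methoxymethoxy)-4-(2-methylbut-3-en-2-yloxy)phenyl]ethan-1-one
Product: 7 1-[4-hydroxy-2,6-bis(methoxymethoxy)-3-(3-methylbut-2-en-1-yl)phenyl]ethan-1-one, via prenyl cyclohexadienone 6 (not isolated)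
Conditions: PhNEt2, 130–140 °C
Reagents that add atoms: none
Why: In this aromatic Claisen rearrangement the [3,3] shift transposes the 1,1-dimethylallyl group so that a normal prenyl chain arrives at one of two equivalent ortho carbons, and enolisation of dienone 6 releases O-4 as the only free phenol, the weakly basic solvent suppressing ionisation of the tertiary ether.

Step 5
Reactants: 7 1-[4-hydroxy-2,6-bis(methoxymethoxy)-3-(3-methylbut-2-en-1-yl)phenyl]ethan-1-one
Product: 8 1-[2,6-bis(methoxymethoxy)-3-(3-methylbut-2-en-1-yl)-4-(triisopropylsilyloxy)phenyl]ethan-1-one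
Conditions: TIPSCl, imidazole, DMF, rt
Reagents that add atoms: triisopropylsilyl chloride (TIPSCl), CC(C)[Si](Cl)(C(C)C)C(C)C
Why: This is an imidazole-promoted silylation of a phenol, and the bulky TIPS group is chosen because the silyl ether of an acidic phenol must survive the pH 10.5 medium of the next step.

Step 6
Reactants: 8 1-[2,6-bis(methoxymethoxy)-3-(3-methylbut-2-en-1-yl)-4-(triisopropylsilyloxy)phenyl]ethan-1-one
Product: 9 1-[3-{[(2R)-3,3-dimethyloxiran-2-yl]methyl}-2,6-bis(methoxymethoxy)-4-(triisopropylsilyloxy)phenyl]ethan-1-one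
Conditions: D-fructose-derived Shi ketone (30 mol%), Oxone, K2CO3, Bu4NHSO4 (cat.), MeCN–DMM, aq. Na2B4O7/Na2EDTA buffer (pH 10.5), 0 °C
Reagents that add atoms: Oxone (active component potassium peroxymonosulfate), [K+].[O-]S(=O)(=O)OO
Why: In the Shi asymmetric epoxidation the chiral dioxirane of the catalyst attacks the electron-rich trisubstituted alkene through the spiro transition state on the face that gives (R)-configured epoxide carbons from trans- and trisubstituted alkenes, which sets C3, while the silyl ether keeps the phenol from being oxidised or from opening the epoxide under base.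

Step 7
Reactants: 9 1-[3-{[(2R)-3,3-dimethyloxiran-2-yl]methyl}-2,6-bis(methoxymethoxy)-4-(triisopropylsilyloxy)phenyl]ethan-1-one
Product: 10 1-[3-{[(2R)-3,3-dimethyloxiran-2-yl]methyl}-4-hydroxy-2,6-bis(methoxymethoxy)phenyl]ethan-1-one
Conditions: TBAF (1.1 equiv), AcOH (1.5 equiv), THF, 0 °C; neutral aqueous work-up, used without chromatography
Reagents that add atoms: none
Why: Fluoride-induced cleavage of an aryl silyl ether is fast at 0 °C, and the acetic acid buffer protonates the phenoxide as it is released, so the base-induced 5-exo opening of the epoxide should not start and the stereocentre is untouched.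

Step 8
Reactants: 10 1-[3-{[(2R)-3,3-dimethyloxiran-2-yl]methyl}-4-hydroxy-2,6-bis(methoxymethoxy)phenyl]ethan-1-one
Product: 11 1-[(3R)-3-hydroxy-5,7-bis(methoxymethoxy)-2,2-dimethyl-3,4-dihydro-2H-chromen-6-yl]ethan-1-one
Conditions: CSA (10 mol%), dry CH2Cl2, −20 → 0 °C
Reagents that add atoms: none
Why: Camphorsulfonic acid protonates the oxirane oxygen, the bond from oxygen to the tertiary carbon lengthens and positive charge builds up there, and the O-4 phenol captures that carbon in a loose transition state between SN1 and SN2, which makes O1–C2 and leaves the former oxirane oxygen on C3 as the hydroxyl. The closest known reaction type is the acid-catalysed cyclisation of ortho-(2,3-epoxy-3-methylbutyl)phenols to 3-hydroxy-2,2-dimethylchromans, the counterpart of the base-induced closure that leads to 2-(2-hydroxypropan-2-yl)dihydrobenzofurans. The dihydropyran closes in the 6-endo-tet mode. No stereocentre is created, since C2 carries two methyl groups and C3 keeps its (R) configuration because its C–O bond takes no part, so the enantiopurity of 11 should equal that of 10. Two selectivities are needed: 6-endo over 5-exo is secured by the two methyl groups that stabilise the cationic tertiary centre under acid and by the low nucleophilicity of a phenol para to an acetyl group (late, charge-controlled transition state), and O-4 over O-2 is secured by the MOM ether on O-2, which leaves O-4 as the only proton-bearing nucleophile beside the side chain. Catalytic acid in a dry, non-nucleophilic solvent at low temperature should leave the aryl MOM acetals intact and hold back the Meinwald shift to the ketone.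

Step 9
Reactants: 12 4-hydroxybenzaldehyde
Product: 13 4-(methoxymethoxy)benzaldehyde
Conditions: MOMCl, i-Pr2NEt, CH2Cl2, 0 °C → rt
Reagents that add atoms: chloromethyl methyl ether (MOMCl), COCCl
Why: MOM protection of the phenol under amine base keeps the aldehyde from being deactivated as its phenoxide in the aldol condensation.

Step 10
Reactants: 11 1-[(3R)-3-hydroxy-5,7-bis(methoxymethoxy)-2,2-dimethyl-3,4-dihydro-2H-chromen-6-yl]ethan-1-one; 13 4-(methoxymethoxy)benzaldehyde
Product: 15 (2E)-1-[(3R)-3-hydroxy-5,7-bis(methoxymethoxy)-2,2-dimethyl-3,4-dihydro-2H-chromen-6-yl]-3-[4-(methoxymethoxy)phenyl]prop-2-en-1-one, via aldol adduct 14 (not isolated)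
Conditions: KOH, EtOH–H2O, rt
Reagents that add atoms: none
Why: In the Claisen–Schmidt condensation the methyl ketone enolate adds to the non-enolisable aldehyde and aldol 14 loses water by E1cB elimination to the thermodynamically favoured E-enone, the MOM acetals, the chroman and the non-epimerisable C3 carbinol being stable to hydroxide.

Step 11
Reactants: 15 (2E)-1-[(3R)-3-hydroxy-5,7-bis(methoxymethoxy)-2,2-dimethyl-3,4-dihydro-2H-chromen-6-yl]-3-[4-(methoxymethoxy)phenyl]prop-2-en-1-one
Product: 16 (2E)-1-[(3R)-3,5,7-trihydroxy-2,2-dimethyl-3,4-dihydro-2H-chromen-6-yl]-3-(4-hydroxyphenyl)prop-2-en-1-one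
Conditions: HCl (1.25 M in MeOH), rt, closely monitored; dilution with cold water, extraction without basic wash
Reagents that add atoms: none
Why: Acid-catalysed transacetalisation of the three aryl MOM ethers to methanol, a method established for other 2',6'-dihydroxychalcones, frees the phenols under conditions in which the tertiary alkyl aryl ether, the secondary alcohol and the E-enone persist, and short contact at room temperature limits cyclisation to the flavanone.

**Compound list**
1 | 2,4,6-trihydroxyacetophenone | CC(=O)c1c(O)cc(O)cc1O | starting material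
2 | 3-chloro-3-methylbut-1-yne | CC(C)(Cl)C#C | starting material
3 | 1-[2,6-dihydroxy-4-(2-methylbut-3-yn-2-yloxy)phenyl]ethan-1-one | CC(=O)c1c(O)cc(OC(C)(C)C#C)cc1O | intermediate
4 | 1-[2,6-bis(methoxymethoxy)-4-(2-methylbut-3-yn-2-yloxy)phenyl]ethan-1-one | CC(=O)c1c(OCOC)cc(OC(C)(C)C#C)cc1OCOC | intermediate
5 | 1-[2,6-bis(methoxymethoxy)-4-(2-methylbut-3-en-2-yloxy)phenyl]ethan-1-one | CC(=O)c1c(OCOC)cc(OC(C)(C)C=C)cc1OCOC | intermediate
6 | 4-acetyl-3,5-bis(methoxymethoxy)-6-(3-methylbut-2-en-1-yl)cyclohexa-2,4-dien-1-one (racemic at C6, not isolated) | CC(=O)C1=C(OCOC)C(CC=C(C)C)C(=O)C=C1OCOC | intermediate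
7 | 1-[4-hydroxy-2,6-bis(methoxymethoxy)-3-(3-methylbut-2-en-1-yl)phenyl]ethan-1-one | CC(=O)c1c(OCOC)cc(O)c(CC=C(C)C)c1OCOC | intermediate
8 | 1-[2,6-bis(methoxymethoxy)-3-(3-methylbut-2-en-1-yl)-4-(triisopropylsilyloxy)phenyl]ethan-1-one | CC(=O)c1c(OCOC)cc(O[Si](C(C)C)(C(C)C)C(C)C)c(CC=C(C)C)c1OCOC | intermediate
9 | 1-[3-{[(2R)-3,3-dimethyloxiran-2-yl]methyl}-2,6-bis(methoxymethoxy)-4-(triisopropylsilyloxy)phenyl]ethan-1-one | CC1(C)O[C@@H]1Cc1c(O[Si](C(C)C)(C(C)C)C(C)C)cc(OCOC)c(C(C)=O)c1OCOC | intermediate
10 | 1-[3-{[(2R)-3,3-dimethyloxiran-2-yl]methyl}-4-hydroxy-2,6-bis(methoxymethoxy)phenyl]ethan-1-one | CC1(C)O[C@@H]1Cc1c(O)cc(OCOC)c(C(C)=O)c1OCOC | intermediate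
11 | 1-[(3R)-3-hydroxy-5,7-bis(methoxymethoxy)-2,2-dimethyl-3,4-dihydro-2H-chromen-6-yl]ethan-1-one | CC1(C)Oc2cc(OCOC)c(C(C)=O)c(OCOC)c2C[C@H]1O | intermediate
12 | 4-hydroxybenzaldehyde | O=Cc1ccc(O)cc1 | starting material
13 | 4-(methoxymethoxy)benzaldehyde | COCOc1ccc(C=O)cc1 | intermediate
14 | 3-hydroxy-1-[(3R)-3-hydroxy-5,7-bis(methoxymethoxy)-2,2-dimethyl-3,4-dihydro-2H-chromen-6-yl]-3-[4-(methoxymethoxy)phenyl]propan-1-one (both epimers at the new carbinol, not isolated) | CC1(C)Oc2cc(OCOC)c(C(=O)CC(O)c3ccc(OCOC)cc3)c(OCOC)c2C[C@H]1O | intermediate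
15 | (2E)-1-[(3R)-3-hydroxy-5,7-bis(methoxymethoxy)-2,2-dimethyl-3,4-dihydro-2H-chromen-6-yl]-3-[4-(methoxymethoxy)phenyl]prop-2-en-1-one | CC1(C)Oc2cc(OCOC)c(C(=O)/C=C/c3ccc(OCOC)cc3)c(OCOC)c2C[C@H]1O | intermediate
16 | (2E)-1-[(3R)-3,5,7-trihydroxy-2,2-dimethyl-3,4-dihydro-2H-chromen-6-yl]-3-(4-hydroxyphenyl)prop-2-en-1-one | CC1(C)Oc2cc(O)c(C(=O)/C=C/c3ccc(O)cc3)c(O)c2C[C@H]1O | target

Total step count: 11. Longest linear sequence: 10 (steps 1–8, 10, 11); step 9 is a one-step side branch.

**Steps most likely to fail**

Step 1, regioselective etherification. The polyphenolate may be attacked at ring carbon, at O-2, or twice, so the mono-O-4 ether could be only one of several products. The fallback forms the tertiary ether only when a single phenol is left.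
- Setting out from 1, one equivalent of benzyl bromide with K2CO3 in acetone should give 1-[4-(benzyloxy)-2,6-dihydroxyphenyl]ethan-1-one F1.
- NaH/MOMCl then gives 1-[4-(benzyloxy)-2,6-bis(methoxymethoxy)phenyl]ethan-1-one F2.
- Hydrogenolysis (H2, Pd/C, EtOAc) gives 1-[4-hydroxy-2,6-bis(methoxymethoxy)phenyl]ethan-1-one F3.
- Copper-catalysed etherification of this monophenol with 2 rejoins the route at 4.

Step 8, pyran closure. Three side processes are possible: attack at the secondary epoxide carbon (5-exo closure), participation of the neighbouring MOM oxygen with loss of its acetal, and a hydride shift of the activated epoxide. The fallback builds the pyran before the oxygen at C3 is introduced, so no ring-size choice arises. It also avoids handling the epoxy phenol.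
- Setting out from 4, heating in PhNEt2 at about 140 °C (propargyl Claisen shift, [1,5]-H shift, oxa-6π closure) should give 1-[5,7-bis(methoxymethoxy)-2,2-dimethyl-2H-chromen-6-yl]ethan-1-one F4.
- Jacobsen epoxidation with the (R,R)-Mn(salen) catalyst, NaOCl and 4-phenylpyridine N-oxide gives 1-[(3R,4R)-3,4-epoxy-5,7-bis(methoxymethoxy)-2,2-dimethylchroman-6-yl]ethan-1-one F5.
- Hydrogenolysis of the benzylic C4–O bond (H2, Pd/C, EtOAc) keeps the C3–O bond and rejoins the route at 11.

Step 11, global deprotection. During the time needed to cleave the slower B-ring acetal, a liberated ortho hydroxyl may add to the enone (chalcone-to-flavanone isomerisation). The fallback moves the acid step ahead of enone formation.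
- Setting out from 11, methanolic HCl removes both MOM groups while no enone is present and gives 1-[(3R)-3,5,7-trihydroxy-2,2-dimethyl-3,4-dihydro-2H-chromen-6-yl]ethan-1-one F6.
- F6 is condensed with unprotected 12 in concentrated aqueous-ethanolic KOH, a medium that holds the product as the ring-open polyphenolate.
- Rapid acidification in the cold to about pH 5 rejoins the route at 16.

**Further compounds**
F1 | step 1 | 1-[4-(benzyloxy)-2,6-dihydroxyphenyl]ethan-1-one | CC(=O)c1c(O)cc(OCc2ccccc2)cc1O
F2 | step 1 | 1-[4-(benzyloxy)-2,6-bis(methoxymethoxy)phenyl]ethan-1-one | CC(=O)c1c(OCOC)cc(OCc2ccccc2)cc1OCOC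
F3 | step 1 | 1-[4-hydroxy-2,6-bis(methoxymethoxy)phenyl]ethan-1-one | CC(=O)c1c(OCOC)cc(O)cc1OCOC
F4 | step 8 | 1-[5,7-bis(methoxymethoxy)-2,2-dimethyl-2H-chromen-6-yl]ethan-1-one | CC(=O)c1c(OCOC)cc2OC(C)(C)C=Cc2c1OCOC
F5 | step 8 | 1-[(3R,4R)-3,4-epoxy-5,7-bis(methoxymethoxy)-2,2-dimethylchroman-6-yl]ethan-1-one | CC(=O)c1c(OCOC)cc2OC(C)(C)[C@@H]3O[C@@H]3c2c1OCOC
F6 | step 11 | 1-[(3R)-3,5,7-trihydroxy-2,2-dimethyl-3,4-dihydro-2H-chromen-6-yl]ethan-1-one | CC1(C)Oc2cc(O)c(C(C)=O)c(O)c2C[C@H]1O
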